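## The problem

Atom numbers used throughout: the cyclopentene is C1–C5 (C3=C4, methyl C17 on C4), fused at C1–C5 to the seven-membered ring C5–C10. C6 bears OH, C7 the side chain, C9 the acetate and C10 the exocyclic methylene C18. The side chain is C11 (methyl C19), C12, C13=C14 and C15 (OH, two methyls).

- The skeleton is a trans-fused hydroazulene (H-1 and H-5 anti) in which every carbon of the seven-membered ring carries a substituent or a functional group.
- There are six stereocentres: C1, C5, C6, C7 and C9 on the ring and C11 outside it. C4 on C5 is anti to O6, whereas O6, C11 (on C7) and O9 all lie on one face.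
- O6 and O9 are cis but 1,4 to each other, too far apart for one to direct the other, so they must either arrive together or be set independently.
- O6 can control its neighbours: a nucleophile enters C5 anti to it, a tether from it delivers carbon to C7 syn, and a ring through O6 and C7 offers a convex face for C11. C5 in turn controls C1 (trans).
- Groups that will not survive rough treatment: the tertiary allylic alcohol (ionisation), the allylic acetate beside the exocyclic methylene, and the skipped C3=C4/C5 olefin, which would move into conjugation if C6 were ever a ketone under base. Of the two secondary hydroxyls only the less hindered one (C9) is acetylated.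
- The enabling feature is the oxidation pattern of the seven-membered ring itself: C10 (carbonyl level), C9–O and C6–O cis across C7–C8, and carbon substituents on C1 and C5. This is the pattern of tropone 1 after photooxygenation across its C2–C5 diene, which leaves a ketone at C10, an enone C1=C5 and an olefin C7=C8 exactly where they are needed. The seven-membered ring need not be closed at all.

## Retrosynthesis

**23 ⇒ 22.** The acetate is put on last. In triol 22 the C9 hydroxyl is an unhindered allylic carbinol, the C6 hydroxyl is flanked by the ring fusion and the branched C7, and the C15 hydroxyl is tertiary. No protecting group has to be removed after the acetylation.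

**22 ⇒ 20 + 21.** The C13=C14 bond is cut by cross-metathesis. The partner 21 is a purchased tertiary allylic alcohol that enforces E geometry and brings C14–C16 and C20 in one step. The alternative, adjusting a prenyl terminus by oxidation, would compete with the ring olefins.

**20 ⇒ 19 ⇒ 17.** C14 and C13 are removed one carbon at a time (Wittig methylenation of lactol 19; methoxymethylenation of lactol 17). Both lactols keep O6 tied up, and in 17 C11 is α to a masked aldehyde inside a cis-fused five-membered ring, where the methyl group can equilibrate to the convex face.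

**17 ⇒ 15 ⇒ 14 ⇒ 12 + 13.** The C7–C11 bond is cut as a radical cyclisation of bromoacetal 14 from O6 onto the C7=C8 olefin. A two-atom tether can only deliver C11 to the face of O6, which gives the otherwise awkward cis O6/C7 relationship. The precursor 12 has no stereocentre at C7 or C11, and 13 is a purchased enol ether.

**12 ⇒ 11.** One enzymatic acetylation both resolves the racemic diol 11 and distinguishes the C9 from the C6 hydroxyl. This is preferred to separate protection and resolution steps.

**11 ⇒ 10 ⇒ 9.** The exocyclic methylene comes from the C10 ketone of 9, which is needed earlier as the activating group. The two silyl ethers are removed together.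

**9 ⇒ 8 ⇒ 4 + 5 + 6.** The cyclopentene is cut at C3=C4 (ring-closing metathesis) and then at C5–C4 and C1–C2 (conjugate addition of 5 to the enone of 4, allylation of the enolate with 6). Intermolecular alkylation gives the trans ring fusion that a cycloaddition onto C1=C5 would not, and the C6 silyloxy group sets C5.

**4 ⇒ 2 ⇒ 1.** Both C–O bonds are cut at once: the endoperoxide 2 is the [4+2] adduct of singlet oxygen and tropone 1. This is the key simplification. An achiral, flat, purchased seven-membered ring becomes a ring with C6 and C9 set cis and with every carbon differentiated. The forward reaction must be periselective and the labile adduct must be reduced and protected without aromatisation.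

## Roads not taken

**Alternative 1:** the most obvious plan keeps the conjugate addition/allylation/metathesis annulation but builds the seven-membered enone A1 from an acyclic, chiral-pool chain by ring-closing metathesis. It would annulate to the 9-deoxy ketone A2 and introduce O9 last by α-hydroxylation of the C10 ketone enolate. The chosen plan is better for three reasons:
- C6, C7 and C11 of A1 each need their own acyclic control element.
- Nothing in A2 ties the incoming O9 to the face of O6 (a 1,4 relationship across the ring), so the C9 configuration is left to an enolate face that the C7 side chain may well shield.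
- The route needs two metatheses in the presence of the side-chain olefin and is longer.

**Alternative 2:** an oxidopyrylium (5+2) cycloaddition from a furan-derived pyranone would give the oxa-bridged dienone A3, which has the same carbon pattern (C10 ketone, C1=C5 enone, C7=C8 olefin). The chosen plan is better because:
- A3 carries only one oxygen for C6 and C9, so cleaving the bridge leaves one hydroxyl and O9 must be re-introduced.
- The bridge forces nucleophiles onto the enone face syn to the bridging oxygen, which places C4 cis to O6, the opposite of what the target needs.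
- In the monocyclic compound 4 the same oxygen substituents direct the nucleophile anti, as required.

**Alternative 3:** the seven-membered ring could be closed last at C9–C10 by an intramolecular Nozaki–Hiyama–Kishi reaction (CrCl2/NiCl2) of the vinyl iodide–aldehyde A4. This would form the C9 carbinol and the methylene in one step. The chosen plan is better because:
- A4 already contains C1, C5, C6, C7 and C11, on a trans-1,5-disubstituted cyclopentene whose assembly is the real problem.
- The C9 configuration would depend on a medium-ring transition state with no link to O6.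
- The ring closure is entropically the weakest step of such a route, whereas here no seven-membered ring is closed.

Key step: step 1

Remark 1: the SMILES is read as drawn: trans ring fusion, with 6-OH, the C7 side chain and 9-OAc on one face; absolute configuration (1S,5R,6S,7R,9R,11S).
Remark 2: compounds 2–11 are racemic; their SMILES and descriptors show the enantiomer that is kept in step 7.

## Route

Step 1
Reactants: 1 tropone
Product: 2 (1R,5S)-6,7-dioxabicyclo[3.2.2]nona-3,8-dien-2-one (racemate)
Conditions: O2, tetraphenylporphyrin (cat.), visible light, CH2Cl2, −20 °C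
Reagents that add atoms: dioxygen O=O
Why: Singlet oxygen adds suprafacially in a [4+2] cycloaddition across C2–C5 of the troponoid triene (C9 and C6 of the target); the closest known reaction type is the photooxygenation of cyclic 1,3-dienes to endoperoxides, which is documented for tropone itself. The only ring closed is the six-membered 1,2-dioxane, closed by the cycloaddition (bicyclo[3.2.2] skeleton). The two new stereocentres C6 and C9 arise in one event and are necessarily cis, because both C–O bonds form on one face of the planar ring; the product is racemic and the absolute sense is chosen in step 7. The step needs periselectivity ([4+2] rather than [6+2], [2+2] or ene) and site selectivity: the carbonyl makes C2–C5 the only s-cis diene whose addition leaves a conjugated enone, and there are no allylic hydrogens for an ene reaction. The flat ring thereby becomes one in which every carbon is differentiated: C10 ketone, C1=C5 enone for the two C–C bonds, C7=C8 olefin between the two C–O bonds. Low temperature and neutral work-up are needed because H-9 of 2 is acidic (Kornblum–DeLaMare isomerisation).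

Step 2
Reactants: 2 (1R,5S)-6,7-dioxabicyclo[3.2.2]nona-3,8-dien-2-one
Product: 4 (2R,5S)-2,5-bis(tert-butyldimethylsilyloxy)cyclohepta-3,6-dien-1-one, via diol 3 (not isolated)
Conditions: thiourea, MeOH/CH2Cl2, −30 °C; cold evaporation; then t-BuMe2SiOSO2CF3, 2,6-lutidine, CH2Cl2, −78 °C
Reagents that add atoms: tert-butyldimethylsilyl trifluoromethanesulfonate CC(C)(C)[Si](C)(C)OS(=O)(=O)C(F)(F)F
Why: Thiourea cleaves the O–O bond without touching either C–O bond, so both configurations are retained; the labile cis-diol 3 is silylated cold before it can enolise. Peroxide-to-diol reduction followed by silyl protection is standard for diene endoperoxides.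

Step 3
Reactants: 4 (2R,5S)-2,5-bis(tert-butyldimethylsilyloxy)cyclohepta-3,6-dien-1-one; 5 isopropenylmagnesium bromide; 6 allyl iodide
Product: 8 (2R,5S,6R,7S)-2,5-bis(tert-butyldimethylsilyloxy)-6-(prop-1-en-2-yl)-7-(prop-2-en-1-yl)cyclohept-3-en-1-one, via bromomagnesium enolate 7 (not isolated)
Conditions: 5 (2.2 equiv), CuI (1.1 equiv), THF, −78 °C; add 4; then 6, DMPU, −78 → −30 °C
Reagents that add atoms: none
Why: The preformed isopropenyl cuprate adds to the enone at C5 anti to the γ-silyloxy group (both silyloxy groups shield the same face), and the regiodefined enolate 7 is C-allylated at C1 trans to the new C5 substituent; this is the three-component conjugate addition–enolate alkylation known for γ-silyloxy cycloalkenones. C1 is also α to the ketone, so the trans arrangement is the thermodynamic one as well.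

Step 4
Reactants: 8 (2R,5S,6R,7S)-2,5-bis(tert-butyldimethylsilyloxy)-6-(prop-1-en-2-yl)-7-(prop-2-en-1-yl)cyclohept-3-en-1-one
Product: 9 (3aR,4S,7R,8aS)-4,7-bis(tert-butyldimethylsilyloxy)-3-methyl-3a,4,7,8a-tetrahydroazulen-8(1H)-one
Conditions: second-generation Grubbs catalyst (H2IMes)(PCy3)Cl2Ru=CHPh (cat.), CH2Cl2, 40 °C
Reagents that add atoms: none
Why: Ring-closing metathesis between the allyl and isopropenyl groups closes the trisubstituted cyclopentene (C3=C4) with loss of ethylene. The ring olefin C7=C8, flanked by two silyloxy-bearing carbons, is a poor metathesis partner, and the trans ring fusion from step 3 is retained.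

Step 5
Reactants: 9 (3aR,4S,7R,8aS)-4,7-bis(tert-butyldimethylsilyloxy)-3-methyl-3a,4,7,8a-tetrahydroazulen-8(1H)-one
Product: 10 (3aR,4S,7R,8aS)-4,7-bis(tert-butyldimethylsilyloxy)-3-methyl-8-methylidene-1,3a,4,7,8,8a-hexahydroazulene
Conditions: Cp2TiMe2, toluene, 65 °C, dark
Reagents that add atoms: dimethyltitanocene [CH3-].[CH3-].[Ti+4].c1cc[cH-]c1.c1cc[cH-]c1
Why: Petasis methylenation converts the hindered, enolisable α-silyloxy ketone into the exocyclic methylene under non-basic conditions, so C1 and C9 are not epimerised.

Step 6
Reactants: 10 (3aR,4S,7R,8aS)-4,7-bis(tert-butyldimethylsilyloxy)-3-methyl-8-methylidene-1,3a,4,7,8,8a-hexahydroazulene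
Product: 11 (3aR,4S,7R,8aS)-3-methyl-8-methylidene-1,3a,4,7,8,8a-hexahydroazulene-4,7-diol (racemate)
Conditions: Bu4NF, THF, 0 → 23 °C
Reagents that add atoms: none
Why: Fluoride removes both secondary silyl ethers; no stereocentre is affected.

Step 7
Reactants: 11 (3aR,4S,7R,8aS)-3-methyl-8-methylidene-1,3a,4,7,8,8a-hexahydroazulene-4,7-diol (racemate)
Product: 12 (3aR,4S,7R,8aS)-4-hydroxy-3-methyl-8-methylidene-1,3a,4,7,8,8a-hexahydroazulen-7-yl acetate (single enantiomer)
Conditions: immobilised Burkholderia cepacia lipase, vinyl acetate, t-BuOMe, 30 °C, to about half conversion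
Reagents that add atoms: vinyl acetate CC(=O)OC=C
Why: Lipase-catalysed transesterification acylates secondary carbinols of one absolute sense; at C9 the larger group is C10 and the smaller C8, so by the empirical size rule the 9R carbinol is the fast one. The enzyme also avoids the hindered C6 hydroxyl next to the ring fusion, so one operation resolves the racemate and differentiates the two hydroxyls. The mirror-image diol stays unacylated and is separated.

Step 8
Reactants: 12 (3aR,4S,7R,8aS)-4-hydroxy-3-methyl-8-methylidene-1,3a,4,7,8,8a-hexahydroazulen-7-yl acetate; 13 ethyl prop-1-enyl ether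
Product: 14 (3aR,4S,7R,8aS)-4-(2-bromo-1-ethoxypropoxy)-3-methyl-8-methylidene-1,3a,4,7,8,8a-hexahydroazulen-7-yl acetate (mixture at the two new side-chain centres)
Conditions: 13 (excess), N-bromosuccinimide, CH2Cl2, −40 → 0 °C
Reagents that add atoms: N-bromosuccinimide O=C1CCC(=O)N1Br
Why: Bromoacetalisation: the enol ether is brominated and the C6 hydroxyl captures the oxocarbenium ion, giving the mixed α-bromo acetal for a Ueno–Stork cyclisation. The enol ether is far more nucleophilic than the other olefins.

Step 9
Reactants: 14 (3aR,4S,7R,8aS)-4-(2-bromo-1-ethoxypropoxy)-3-methyl-8-methylidene-1,3a,4,7,8,8a-hexahydroazulen-7-yl acetate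
Product: 15 tricyclic ethyl acetal: tetrahydrofuran O6–C12H(OEt)–C11H(CH3)–C7 cis-fused at C6–C7 (1S,5R,6S,7R,9R,11R; both C12 anomers), 9-acetate
Conditions: Bu3SnH, AIBN (cat.), benzene, 80 °C, slow addition
Reagents that add atoms: none
Why: Ueno–Stork radical cyclisation: the C11 radical closes 5-exo-trig onto C7 of the C7=C8 olefin, and the two-atom tether from O6 allows only cis fusion, so C11 is delivered to the face of O6 (C7 R); the C8 radical is reduced by the stannane. The methyl on C11 is expected mainly trans to C8 (exo).

Step 10
Reactants: 15 tricyclic ethyl acetal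
Product: 17 lactol diol: 12-hydroxy tetrahydrofuran O6–C12H(OH)–C11H(CH3)–C7 with free 9-OH (1S,5R,6S,7R,9R,11R), via acetoxy lactol 16 (not isolated)
Conditions: 1 M HCl, THF, 23 °C; then K2CO3 (cat.), MeOH, 23 °C
Reagents that add atoms: water O
Why: Acid hydrolyses the ethyl acetal to lactol 16. Methanolic carbonate then removes the acetate, which has served as the C9 protecting group, and equilibrates C11 through the open hydroxy aldehyde to the lactol with the methyl on the convex face, trans to C8; this is the configuration that becomes 11S in 23.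

Step 11
Reactants: 17 lactol diol
Product: 19 six-membered lactol O6–C13H(OH)–C12H2–C11H(CH3)–C7 with free 9-OH (1S,5R,6S,7R,9R,11S), via enol ether 18 (not isolated)
Conditions: [Ph3PCH2OCH3]Cl, KN(SiMe3)2, THF, −78 → 0 °C; then 1 M HCl, THF/H2O, 23 °C
Reagents that add atoms: (methoxymethyl)triphenylphosphonium chloride COC[P+](c1ccccc1)(c1ccccc1)c1ccccc1.[Cl-]; water O
Why: Wittig methoxymethylenation of the lactol (through its open aldehyde) adds C13; acid hydrolysis of enol ether 18 gives the homologous aldehyde, which closes on O6 to the six-membered lactol 19. Low temperature keeps olefination ahead of enolisation of the α-branched aldehyde, and after this step C11 is no longer α to a carbonyl.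

Step 12
Reactants: 19 six-membered lactol
Product: 20 (3aR,4S,5R,7R,8aS)-3-methyl-8-methylidene-5-[(2S)-pent-4-en-2-yl]-1,3a,4,5,6,7,8,8a-octahydroazulene-4,7-diol
Conditions: [Ph3PCH3]Br, KN(SiMe3)2, THF, 0 → 40 °C
Reagents that add atoms: methyltriphenylphosphonium bromide C[P+](c1ccccc1)(c1ccccc1)c1ccccc1.[Br-]
Why: Wittig methylenation of the lactol opens it to the terminal olefin C13=C14 and liberates the C6 hydroxyl; no stereocentre is involved.

Step 13
Reactants: 20 (3aR,4S,5R,7R,8aS)-3-methyl-8-methylidene-5-[(2S)-pent-4-en-2-yl]-1,3a,4,5,6,7,8,8a-octahydroazulene-4,7-diol; 21 2-methylbut-3-en-2-ol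
Product: 22 (3aR,4S,5R,7R,8aS)-5-[(2S,4E)-6-hydroxy-6-methylhept-4-en-2-yl]-3-methyl-8-methylidene-1,3a,4,5,6,7,8,8a-octahydroazulene-4,7-diol
Conditions: 21 (excess), Hoveyda–Grubbs second-generation catalyst (H2IMes)Cl2Ru=CH(C6H4-2-OiPr) (cat.), CH2Cl2, 40 °C
Reagents that add atoms: none
Why: Olefin cross-metathesis between the monosubstituted olefin of 20 and the hindered tertiary allylic alcohol 21 gives the E-disubstituted olefin under thermodynamic control. The 1,1-disubstituted methylene and the trisubstituted ring olefin are much less reactive.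

Step 14
Reactants: 22 (3aR,4S,5R,7R,8aS)-5-[(2S,4E)-6-hydroxy-6-methylhept-4-en-2-yl]-3-methyl-8-methylidene-1,3a,4,5,6,7,8,8a-octahydroazulene-4,7-diol
Product: 23 (3aR,4S,5R,7R,8aS)-4-hydroxy-5-[(2S,4E)-6-hydroxy-6-methylhept-4-en-2-yl]-3-methyl-8-methylidene-1,3a,4,5,6,7,8,8a-octahydroazulen-7-yl acetate
Conditions: immobilised Burkholderia cepacia lipase, vinyl acetate, t-BuOMe, 30 °C
Reagents that add atoms: vinyl acetate CC(=O)OC=C
Why: The recognition used in step 7 now serves regioselection only: the unhindered allylic 9R carbinol is acetylated, while the C6 hydroxyl (flanked by the ring fusion and the branched C7) and the tertiary C15 hydroxyl are not.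

## Compound list

1 | tropone (cyclohepta-2,4,6-trien-1-one) | O=C1C=CC=CC=C1 | starting material
2 | (1R,5S)-6,7-dioxabicyclo[3.2.2]nona-3,8-dien-2-one (racemate) | O=C1C=C[C@@H]2C=C[C@H]1OO2 | intermediate
3 | (2R,5S)-2,5-dihydroxycyclohepta-3,6-dien-1-one (cis; racemate; not isolated) | O=C1C=C[C@@H](O)C=C[C@H]1O | intermediate
4 | (2R,5S)-2,5-bis(tert-butyldimethylsilyloxy)cyclohepta-3,6-dien-1-one (racemate) | O=C1C=C[C@@H](O[Si](C)(C)C(C)(C)C)C=C[C@H]1O[Si](C)(C)C(C)(C)C | intermediate
5 | isopropenylmagnesium bromide (prop-1-en-2-ylmagnesium bromide) | C=C(C)[Mg]Br | starting material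
6 | allyl iodide (3-iodoprop-1-ene) | C=CCI | starting material
7 | bromomagnesium enolate of (2R,5S,6R)-2,5-bis(tert-butyldimethylsilyloxy)-6-(prop-1-en-2-yl)cyclohept-3-en-1-one (racemate; not isolated) | C=C(C)[C@H]1C=C(O[Mg]Br)[C@H](O[Si](C)(C)C(C)(C)C)C=C[C@@H]1O[Si](C)(C)C(C)(C)C | intermediate
8 | (2R,5S,6R,7S)-2,5-bis(tert-butyldimethylsilyloxy)-6-(prop-1-en-2-yl)-7-(prop-2-en-1-yl)cyclohept-3-en-1-one (racemate) | C=CC[C@@H]1C(=O)[C@H](O[Si](C)(C)C(C)(C)C)C=C[C@H](O[Si](C)(C)C(C)(C)C)[C@H]1C(C)=C | intermediate
9 | (3aR,4S,7R,8aS)-4,7-bis(tert-butyldimethylsilyloxy)-3-methyl-3a,4,7,8a-tetrahydroazulen-8(1H)-one (racemate) | O=C1[C@H]2CC=C(C)[C@@H]2[C@@H](O[Si](C)(C)C(C)(C)C)C=C[C@H]1O[Si](C)(C)C(C)(C)C | intermediate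
10 | (3aR,4S,7R,8aS)-4,7-bis(tert-butyldimethylsilyloxy)-3-methyl-8-methylidene-1,3a,4,7,8,8a-hexahydroazulene (racemate) | C=C1[C@H]2CC=C(C)[C@@H]2[C@@H](O[Si](C)(C)C(C)(C)C)C=C[C@H]1O[Si](C)(C)C(C)(C)C | intermediate
11 | (3aR,4S,7R,8aS)-3-methyl-8-methylidene-1,3a,4,7,8,8a-hexahydroazulene-4,7-diol (racemate) | C=C1[C@H]2CC=C(C)[C@@H]2[C@@H](O)C=C[C@H]1O | intermediate
12 | (3aR,4S,7R,8aS)-4-hydroxy-3-methyl-8-methylidene-1,3a,4,7,8,8a-hexahydroazulen-7-yl acetate | C=C1[C@H]2CC=C(C)[C@@H]2[C@@H](O)C=C[C@H]1OC(C)=O | intermediate
13 | ethyl prop-1-enyl ether (1-ethoxyprop-1-ene, E/Z mixture) | CC=COCC | starting material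
14 | (3aR,4S,7R,8aS)-4-(2-bromo-1-ethoxypropoxy)-3-methyl-8-methylidene-1,3a,4,7,8,8a-hexahydroazulen-7-yl acetate (side-chain diastereomers) | C=C1[C@H]2CC=C(C)[C@@H]2[C@@H](OC(OCC)C(C)Br)C=C[C@H]1OC(C)=O | intermediate
15 | tricyclic ethyl acetal: O6–C12H(OEt)–C11H(CH3)–C7 tetrahydrofuran cis-fused at C6–C7, exo-methyl, 9-acetate (both C12 anomers) | C=C1[C@H]2CC=C(C)[C@@H]2[C@H]3OC(OCC)[C@H](C)[C@H]3C[C@H]1OC(C)=O | intermediate
16 | acetoxy lactol: C12 hemiacetal of 15 (not isolated) | C=C1[C@H]2CC=C(C)[C@@H]2[C@H]3OC(O)[C@H](C)[C@H]3C[C@H]1OC(C)=O | intermediate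
17 | lactol diol: C12 hemiacetal with free 9-OH, exo-methyl | C=C1[C@H]2CC=C(C)[C@@H]2[C@H]3OC(O)[C@H](C)[C@H]3C[C@H]1O | intermediate
18 | enol ether: 6,9-diol with C11H(CH3)–CH=CH–OCH3 side chain (E/Z; not isolated) | C=C1[C@H]2CC=C(C)[C@@H]2[C@@H](O)[C@@H]([C@@H](C)C=COC)C[C@H]1O | intermediate
19 | six-membered lactol: O6–C13H(OH)–C12H2–C11H(CH3)–C7 tetrahydropyran cis-fused at C6–C7, free 9-OH | C=C1[C@H]2CC=C(C)[C@@H]2[C@H]3OC(O)C[C@H](C)[C@H]3C[C@H]1O | intermediate
20 | (3aR,4S,5R,7R,8aS)-3-methyl-8-methylidene-5-[(2S)-pent-4-en-2-yl]-1,3a,4,5,6,7,8,8a-octahydroazulene-4,7-diol | C=C1[C@H]2CC=C(C)[C@@H]2[C@@H](O)[C@@H]([C@@H](C)CC=C)C[C@H]1O | intermediate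
21 | 2-methylbut-3-en-2-ol | C=CC(C)(C)O | starting material
22 | (3aR,4S,5R,7R,8aS)-5-[(2S,4E)-6-hydroxy-6-methylhept-4-en-2-yl]-3-methyl-8-methylidene-1,3a,4,5,6,7,8,8a-octahydroazulene-4,7-diol | C=C1[C@H]2CC=C(C)[C@@H]2[C@@H](O)[C@@H]([C@@H](C)C/C=C/C(C)(C)O)C[C@H]1O | intermediate
23 | (3aR,4S,5R,7R,8aS)-4-hydroxy-5-[(2S,4E)-6-hydroxy-6-methylhept-4-en-2-yl]-3-methyl-8-methylidene-1,3a,4,5,6,7,8,8a-octahydroazulen-7-yl acetate | C=C1[C@H]2CC=C(C)[C@@H]2[C@@H](O)[C@@H]([C@@H](C)C/C=C/C(C)(C)O)C[C@H]1OC(C)=O | target

## Step count and least certain steps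

Total: 14 steps. Longest linear sequence: 14 steps (1 → 23); compounds 5, 6, 13 and 21 are purchased.

**Step 1 (key step).**
- Risk: slow cycloaddition, because the troponoid triene is electron-poor and quenches singlet oxygen physically, together with base- or silica-induced Kornblum–DeLaMare isomerisation and aromatisation of 2 during isolation (H-9 lies between the carbonyl and the peroxide).
- Fallback (from 1, back at 2): mask the carbonyl first. O-Ethylation of 1 with Et3OBF4 and exchange with ethylene glycol/Et3N gives tropone ethylene ketal F1, an electron-rich 7,7-dialkoxycycloheptatriene. It should take up singlet oxygen across the same diene to give the ketal endoperoxide F2, which has no acidic α-peroxy hydrogen. Hydrolysis on wet oxalic acid/silica returns 2.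

**Step 2.**
- Risk: loss of water from diol 3 with aromatisation of the ring before both hydroxyls are silylated (enolisation at C9, then departure of the C6 oxygen). This is the weakest point of the route.
- Fallback (from 1 by way of F1 and F2, back at 4): thiourea reduction of F2 gives the ketal diol F3, which cannot enolise. Silylation gives the bis-silyl ketal F4, and pyridinium tosylate in wet acetone unmasks the ketone to give 4.

**Step 3.**
- Risk: proton transfer in enolate 7 before C-allylation (epimerisation at C9, or elimination of the C6 silyloxy group with aromatisation), or poor facial control, because the C9 silyloxy group sits on the face that the allyl group must take.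
- Fallback (from 4 and 5, back at 8): the enolate 7 is trapped on oxygen with allyl chloroformate to give the allyl enol carbonate F5, which is isolated. Pd(PPh3)4 then effects decarboxylative Tsuji–Trost allylation at C1 under neutral conditions to give 8.

**Step 7.**
- Risk: insufficient discrimination between the enantiomers, or competing acylation at C6, because both carbinol environments are cyclic and allylic.
- Fallback (from 11, back at 12): resolution through diastereomers. Coupling of the unhindered C9 hydroxyl of racemic 11 with (S)-O-methylmandelic acid (dicyclohexylcarbodiimide, DMAP) gives the mandelate F6 of the wanted enantiomer and the mandelate F7 of its antipode, separable on silica. Methanolysis of F6 (K2CO3, MeOH) returns enantiopure 11, and acetic anhydride/pyridine at low temperature acetylates the C9 hydroxyl to give 12.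

**Step 10.**
- Risk: incomplete convergence at C11, if the preference of the lactol for the exo-methyl epimer is smaller than assumed.
- Fallback (from 16, back at 17): the acetoxy lactol 16 is oxidised (TEMPO, PhI(OAc)2) to the acetoxy lactone F8. Its α-methyl centre equilibrates with DBU to the epimer on the convex face of the cis-fused bicycle. iBu2AlH (excess, −78 °C) then reduces the lactone to the lactol and removes the acetate, giving 17.

**Step 13.**
- Risk: sluggish cross-metathesis with the hindered tertiary allylic alcohol, homodimerisation of 20, or ruthenium hydride isomerisation of the allylic C9 alcohol.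
- Fallback (from 19, back at 22): Wittig reaction of lactol 19 with the stabilised ylide Ph3P=CHC(O)CH3 (toluene, 80 °C) gives the (E)-enone F9. CH3MgBr/CeCl3 at −78 °C adds 1,2 to the ketone to give 22.

## Further compounds

F1 | step 1 | tropone ethylene ketal (1,4-dioxaspiro[4.6]undeca-6,8,10-triene) | O1CCOC12C=CC=CC=C2
F2 | step 1 | ethylene ketal of endoperoxide 2 (racemate) | O1CCOC12C=C[C@@H]3C=C[C@H]2OO3
F3 | step 2 | ethylene ketal of cis-diol 3 (racemate) | O1CCOC12C=C[C@@H](O)C=C[C@H]2O
F4 | step 2 | ethylene ketal of bis-silyl ether 4 (racemate) | O1CCOC12C=C[C@@H](O[Si](C)(C)C(C)(C)C)C=C[C@H]2O[Si](C)(C)C(C)(C)C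
F5 | step 3 | allyl enol carbonate of enolate 7 (racemate) | C=C(C)[C@H]1C=C(OC(=O)OCC=C)[C@H](O[Si](C)(C)C(C)(C)C)C=C[C@@H]1O[Si](C)(C)C(C)(C)C
F6 | step 7 | C9 (S)-O-methylmandelate of the (3aR,4S,7R,8aS) enantiomer of 11 | C=C1[C@H]2CC=C(C)[C@@H]2[C@@H](O)C=C[C@H]1OC(=O)[C@@H](OC)c1ccccc1
F7 | step 7 | C9 (S)-O-methylmandelate of the (3aS,4R,7S,8aR) enantiomer of 11 | C=C1[C@@H]2CC=C(C)[C@H]2[C@H](O)C=C[C@@H]1OC(=O)[C@@H](OC)c1ccccc1
F8 | step 10 | acetoxy lactone: C12 lactone O6–C12(=O)–C11H(CH3)–C7, cis-fused, exo-methyl, 9-acetate | C=C1[C@H]2CC=C(C)[C@@H]2[C@H]3OC(=O)[C@H](C)[C@H]3C[C@H]1OC(C)=O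
F9 | step 13 | (E)-enone: 6,9-diol with C11H(CH3)–CH2–CH=CH–C(O)CH3 side chain | C=C1[C@H]2CC=C(C)[C@@H]2[C@@H](O)[C@@H]([C@@H](C)C/C=C/C(C)=O)C[C@H]1O
A1 | alternative 1 | (4R,5R)-4-(tert-butyldimethylsilyloxy)-5-[(2S,4E)-6-methyl-6-(triethylsilyloxy)hept-4-en-2-yl]cyclohept-2-en-1-one | O=C1C=C[C@@H](O[Si](C)(C)C(C)(C)C)[C@@H]([C@@H](C)C/C=C/C(C)(C)O[Si](CC)(CC)CC)CC1
A2 | alternative 1 | (3aR,4S,5R,8aS)-4-(tert-butyldimethylsilyloxy)-3-methyl-5-[(2S,4E)-6-methyl-6-(triethylsilyloxy)hept-4-en-2-yl]-3a,4,5,6,7,8a-hexahydroazulen-8(1H)-one | O=C1[C@H]2CC=C(C)[C@@H]2[C@@H](O[Si](C)(C)C(C)(C)C)[C@@H]([C@@H](C)C/C=C/C(C)(C)O[Si](CC)(CC)CC)CC1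
A3 | alternative 2 | (1R,5S)-8-oxabicyclo[3.2.1]octa-3,6-dien-2-one | O=C1C=C[C@@H]2C=C[C@H]1O2
A4 | alternative 3 | vinyl iodide–aldehyde, the C9–C10 seco precursor: cyclopentene bearing 1-iodovinyl at C1 and the C6(OSi)–C7(side chain)–C8–C9HO chain at C5 | C=C(I)[C@H]1CC=C(C)[C@@H]1[C@@H](O[Si](C)(C)C(C)(C)C)[C@@H]([C@@H](C)C/C=C/C(C)(C)O[Si](CC)(CC)CC)CC=O
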